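I reckon this flask in slowness, the minutes needed per millimolar of target, which is the inverse of the rate. I treat it as two waits in a row, one for substrate and one for partner. Each wait scales inversely with its own concentration, and the two add.

| setting | green | ochre | violet | red | grey |
|---|---|---|---|---|---|
| substrate | 100 mM | 40.0 mM | 300 mM | 100 mM | 100 mM |
| partner | 300 mM | 240 mM | 300 mM | 300 mM | 300 mM |
| free catalyst | 1.00 mM | 1.00 mM | 1.00 mM | 3.00 mM | 1.00 mM |
| time |  |  |  |  | 510 min |

- green run (time / min: [target] / mM): 6.1: 6.7; 18: 16.1; 35: 25.2; 56: 31.7; 80: 37.6; 110: 42.2; 140: 45.9; 170: 46.9
- ochre run (time / min: [target] / mM): 6.1: 4.4; 18: 5.5; 35: 10.8; 56: 11.8; 80: 16.1; 110: 17.1; 140: 17.4; 170: 18.5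
- violet run (time / min: [target] / mM): 6.1: 12.5; 18: 34.3; 35: 58.1; 56: 80.4; 80: 97.7; 110: 114.4; 140: 126.8; 170: 132.5
- red run (time / min: [target] / mM): 6.1: 15.7; 18: 32.2; 35: 44.7; 56: 51.0; 80: 55.5; 110: 58.9; 140: 57.8; 170: 58.9

(scatter of a reading: 0.8 mM)

- the exponent of [substrate] in the starting rate at the charge of the green run (at the point where two percent of the substrate have become target) (one fixed amount of target, the same in the runs compared)
- the exponent of [partner] in the starting rate at the charge of the green run (at the point where two percent of the substrate have become target)
- target in the grey run at 510 min, as a share of the substrate charged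

- Overall: substrate + partner -> target, with free catalyst as catalyst.
- Constant volume, constant temperature.
- A reading of a species includes what of it is bound.
- "The second partner" is partner.
- An order is taken over about fifteen percent of the charge, up and down.

The first reading of the green run gives a rate of 1.10 mM min⁻¹, and that of the violet run gives 2.05 mM min⁻¹, so the violet run has 0.536 of the slowness of the green run. Both have the same [partner], and the violet run cuts the substrate wait to a third. So the substrate wait in the green run reads 0.696 of its whole slowness, and the partner wait reads 0.304. The substrate wait is longer.

I carry this number, the substrate's share of slowness, the substrate wait divided by the whole slowness. In this picture it is the exponent of [substrate], and the remainder, 0.304, is the exponent of [partner].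

Now the slowing. The green run starts at 1.10 mM min⁻¹ and reads 0.0783 mM min⁻¹ between 110 min and 170 min, a fall by a factor of 14.0. The substrate and partner turned into the 45.9 mM of target read at 140 min lengthen the two waits together by a factor of 1.65. A factor of 8.52 stays outside the two waits.

The grey run has the charge of the green run. Held at that late rate, it gains 26.6 mM after 170 min, but the rate is still falling. The red run, with 3.00 mM of free catalyst, reads 58.9 mM at 110 min and 58.9 mM at 170 min. I take that level, 58.9%, as my figure for the grey run.

The forecast gives 0.7, 0.5 and 56%, and says: “Grey should approach equilibrium, near 56%.” Its substrate exponent stands close to mine, though it comes from a saturation constant. Its partner exponent is higher than mine, and its grey figure is lower than mine.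

    free catalyst + substrate → catalyst-substrate complex (15.60 M⁻¹ min⁻¹)
    catalyst-substrate complex + partner → target + free catalyst (14.28 M⁻¹ min⁻¹)
    target → decomposed product (0.001410 min⁻¹)
    2 free catalyst → 2 spent catalyst (22.56 M⁻¹ min⁻¹)

The flask gives exponents of 0.81 and 0.26, and the grey run holds 40.6% of its substrate as target at 510 min, less than the forecast by 15 percentage points. Target decomposes with a mean life of 709 min. My share of 0.696 lies below the substrate exponent, and its remainder lies above the partner exponent. Put to the ochre run, the share multiplies the slowness of the green run by 2.12, which gives a rate of 0.519 mM min⁻¹, and the ochre run shows 0.44 mM min⁻¹ where two percent of the substrate of the green run have turned.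

The earlier runs and the new flask are simulated with made-up constants, noise included.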